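(All runs are calculated for an exercise, noise included.)

The constants were not before the meeting, which had two earlier runs and four new flasks to rank, each with 0.20 M of first end groups.

| flask | first end groups | second end groups | remark | time |
|---|---|---|---|---|
| summer | 0.20 M | 0.45 equiv | run made earlier |  |
| dusk | 0.20 M | 2.3 equiv | run made earlier |  |
| east | 0.20 M | 0.740 equiv |  | 5.0 min |
| south-east | 0.20 M | 0.360 equiv |  | 5.0 min |
| north | 0.20 M | 1.10 equiv |  | 5.0 min |
| west | 0.20 M | 1.70 equiv |  | 5.0 min |

| run | time / min | links / % |
|---|---|---|
| summer | 0.667 | 38.4 |
| summer | 1.33 | 41.5 |
| summer | 2.00 | 41.7 |
| summer | 3.00 | 42.4 |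
| summer | 4.00 | 41.7 |
| summer | 5.00 | 41.9 |
| dusk | 0.667 | 94.9 |
| dusk | 1.33 | 97.3 |
| dusk | 2.00 | 98.5 |
| dusk | 3.00 | 99.1 |
| dusk | 4.00 | 100.8 |
| dusk | 5.00 | 100.2 |

(standard deviation of a reading: 1 percentage point)

- all flasks from highest to lowest amount of links, in percent of the first end groups charged, at 5.0 min (east / south-east / north / west)
- the amount of links, in percent of the first end groups charged of the flask you put first, at 5.0 min
- the amount of links, in percent of the first end groups charged of the flask you put last, at 5.0 min



The first member read the summer run, where second end groups, charged at 0.45 equiv, are the limiting reagent. Its links stand about flat from 2.00 min on and read 41.9 % at 5.00 min.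

The member proposed to take the fast step as over and to count what it leaves. Dividing that reading by the charge gives 0.931, the usable share: links at the plateau per second end group charged, read from a reading good to 1 percentage point.

A second member answered that the dusk run, with 2.3 equiv of second end groups, reads 100.2 % at 5.00 min, so first end groups can be taken as used up there, within the scatter. The meeting agreed to apply the share to flasks short of second end groups. My own reckoning for south-east, charged at 0.360 equiv, is 33.5 %.

The forecast gave the order west > north > east > south-east, with west at 99.5 % (range 98 % to 100.5 %) and south-east at 33.5 % (range 32.5 % to 34.5 %). Its author held that “the reaction is effectively irreversible”.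

    first end groups + second end groups → links (k = 0.460 M⁻¹ s⁻¹)
    2 second end groups → self-condensation product (k = 0.0580 M⁻¹ s⁻¹)

The flasks give west > north > east > south-east, with west at 99.7 % and south-east at 34.3 %. South-east, with 0 % of its second end groups left at 5.00 min, shows 0.953 links per second end group charged, against the usable share of 0.931. West's links have moved 5 points, which is outside the forecast's range, with its charge down at 1.23 equiv or, with the charge held, its time down at 1.06 min. The neighbour flask charged at 0.680 equiv would have 63.3 % by the usable share, but it stands at 61.3 %, with 0.00668 M of self-condensation product.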